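**Retrosynthetic overview**
1. Last bond: the C-3 ester, from the eremophilane 3β-alcohol and (2E,4E,6R)-4,6-dimethylocta-2,4-dienoic acid. The C-3 oxygen comes from a vinylogous Rubottom oxidation of the linear dienone, and Δ1 from quinone dehydrogenation.
2. C-7 carbinol (OH cis to the C-5 methyl): 1,2-addition of a 2-(silyloxymethyl)vinyllithium to C-8 of an O-silylated diosphenol, then α-ketol shift of the alkenyl group from C-8 to C-7.
3. The diosphenol comes from dehydrofukinone by ozonolytic loss of the isopropylidene group; the C3 unit returns, already oxygenated, in line 2.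
4. Key step: rings A and B are formed together, in one operation, by closing the C-5–C-10 bond across the ten-membered ring of germacrone. Asymmetric proton-initiated transannular cyclisation gives the eudesm-4-yl cation, and 1,2-H then 1,2-Me shifts give the eremophilane (dehydrofukinone).
5. The side-chain acid comes from (R)-2-methylbutan-1-ol by oxidation/Wittig, Horner–Wadsworth–Emmons and saponification.

Assumption/convention: eremophilane numbering is used (C-8 ketone, C-7 carbinol, C-9=C-10, C-1=C-2, C-3 ester carbon, C-4 CH–CH3, C-5 quaternary C–CH3, C-11 side-chain alkene carbon, C-12 CH2OAc, C-13 =CH2); α is the face of the two ring methyls; the target is (3S,4S,5S,7S) with a (2E,4E,6R) acyl group; germacrone (achiral bulk isolate), 2-bromoprop-2-en-1-ol and (R)-2-methylbutan-1-ol are taken as purchasable.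

**Step 1**
Reactants: 1 germacrone, (3E,7E)-3,7-dimethyl-10-(propan-2-ylidene)cyclodeca-3,7-dien-1-one
Product: 5 (4R,5S)-eremophila-7(11),9-dien-8-one (dehydrofukinone; 4,5-methyls cis), via eudesm-4-yl cation 2 (not isolated), via eudesm-5-yl cation 3 (not isolated), via eremophil-10-yl cation 4 (not isolated)
Conditions: confined chiral imidodiphosphorimidate Brønsted acid (IDPi, 5 mol %; antipode chosen to give 5S), CH2Cl2–HFIP 4:1, −40 → 0 °C
Reagents that add atoms: none
Why: Proposed new method: the chiral acid protonates C-1 of one of the two rapidly interconverting crossed conformers of achiral 1 while C-5 of the 4,5-alkene closes onto C-10 (acid-induced transannular cyclisation of germacrone to trans-fused eudesmanes is known, and enantioselective protonation-initiated polyene cyclisation is the closest asymmetric precedent), and because the confined counter-anion is non-basic cation 2 is not deprotonated but follows the antiperiplanar, suprafacial shifts of the biosynthesis (H-5 to C-4 giving 3, then the C-10 methyl to C-5 giving 4; the Westphalen-type backbone rearrangement is the closest laboratory analogue) until loss of H-9 gives the cross-conjugated dienone as thermodynamic sink, so the catalyst sets C-5 (S) and the two suprafacial shifts set C-4 (R, methyls cis).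

**Step 2**
Reactants: 5 (4R,5S)-eremophila-7(11),9-dien-8-one
Product: 7 (4R,5R)-7-hydroxy-11,12,13-trinoreremophila-6,9-dien-8-one (diosphenol), via trinor-7,8-dione 6 (not isolated)
Conditions: O3, CH2Cl2–MeOH 4:1, −78 °C (Sudan Red endpoint); Me2S, −78 °C → rt
Reagents that add atoms: ozone O=[O+][O-]
Why: Ozonolysis: ozone attacks the tetrasubstituted exocyclic enone alkene faster than the trisubstituted ring alkene (as in the ozonolysis of pulegone), Criegee cleavage gives acetone and diketone 6, which enolises toward C-6 to the fully conjugated diosphenol, and no stereocentre is touched.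

**Step 3**
Reactants: 7 (4R,5R)-7-hydroxy-11,12,13-trinoreremophila-6,9-dien-8-one
Product: 8 (4R,5R)-7-(tert-butyldimethylsilyloxy)-11,12,13-trinoreremophila-6,9-dien-8-one
Conditions: TBSCl, imidazole, DMF, rt
Reagents that add atoms: tert-butyldimethylsilyl chloride CC(C)(C)[Si](C)(C)Cl
Why: O-silylation of the acidic enol (silyl enol ether formation) masks C-7 and leaves C-8 as the only, non-enolisable, carbonyl.

**Step 4**
Reactants: 9 2-bromoprop-2-en-1-ol
Product: 10 [(2-bromoprop-2-en-1-yl)oxy](tert-butyl)dimethylsilane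
Conditions: TBSCl, imidazole, CH2Cl2, 0 °C → rt
Reagents that add atoms: tert-butyldimethylsilyl chloride CC(C)(C)[Si](C)(C)Cl
Why: Standard silyl ether formation protects the primary alcohol for the halogen–lithium exchange.

**Step 5**
Reactants: 8 (4R,5R)-7-(tert-butyldimethylsilyloxy)-11,12,13-trinoreremophila-6,9-dien-8-one; 10 [(2-bromoprop-2-en-1-yl)oxy](tert-butyl)dimethylsilane
Product: 12 (4R,5R,8R)-7-(tert-butyldimethylsilyloxy)-8-[3-(tert-butyldimethylsilyloxy)prop-1-en-2-yl]-11,12,13-trinoreremophila-6,9-dien-8-ol, via vinyllithium 11 (not isolated)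
Conditions: 10, t-BuLi (2 equiv), Et2O, −78 °C; then 8, THF, −78 °C; H2O
Reagents that add atoms: none
Why: Bromine–lithium exchange then 1,2-addition of the alkenyllithium to the cross-conjugated ketone, which enters anti to the axial C-5 methyl (as nucleophiles attack steroidal 4-en-3-ones and 1,4-dien-3-ones anti to C-19) and so sets C-8 with the alkenyl group β (axial) and the OH α.

**Step 6**
Reactants: 12 (4R,5R,8R)-7-(tert-butyldimethylsilyloxy)-8-[3-(tert-butyldimethylsilyloxy)prop-1-en-2-yl]-11,12,13-trinoreremophila-6,9-dien-8-ol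
Product: 14 (4R,5S,7S)-7,12-dihydroxyeremophila-9,11(13)-dien-8-one, via alpha-ketol 13 (not isolated)
Conditions: TBAF (3 equiv), THF, 0 → 40 °C
Reagents that add atoms: none
Why: Fluoride removes both silyl groups and the freed C-7 ketone/C-8 tertiary alkoxide undergoes the base-mediated α-ketol (acyloin) rearrangement, driven by conjugation of the new C-8 ketone with Δ9; the axial alkenyl group is the one aligned with the C-7 carbonyl π* and migrates suprafacially on the β face, so C-7 receives the side chain β and the OH α, cis to the C-5 methyl (7S).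

**Step 7**
Reactants: 14 (4R,5S,7S)-7,12-dihydroxyeremophila-9,11(13)-dien-8-one
Product: 15 (4R,5S,7S)-12-acetoxy-7-hydroxyeremophila-9,11(13)-dien-8-one
Conditions: Ac2O (1.1 equiv), pyridine, CH2Cl2, 0 °C
Reagents that add atoms: acetic anhydride CC(=O)OC(C)=O
Why: Chemoselective acetylation of the primary allylic alcohol, the tertiary α-ketol hydroxyl being too hindered to react under these conditions.

**Step 8**
Reactants: 15 (4R,5S,7S)-12-acetoxy-7-hydroxyeremophila-9,11(13)-dien-8-one
Product: 16 (4R,5S,7S)-12-acetoxy-7-hydroxyeremophila-1,9,11(13)-trien-8-one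
Conditions: chloranil (1.5 equiv), t-BuOH, reflux
Reagents that add atoms: none
Why: Quinone dehydrogenation of an enone through its extended dienol to the linear dienone (as steroidal 4-en-3-ones give 4,6-dien-3-ones), the cross-conjugated alternative being impossible because C-7 is quaternary.

**Step 9**
Reactants: 16 (4R,5S,7S)-12-acetoxy-7-hydroxyeremophila-1,9,11(13)-trien-8-one
Product: 18 (3S,4S,5S,7S)-12-acetoxy-3,7-dihydroxyeremophila-1,9,11(13)-trien-8-one, via bis-TMS trienol ether 17 (not isolated)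
Conditions: TMSOTf, Et3N, CH2Cl2, 0 °C; then DMDO (1.0 equiv), acetone, −40 °C; aq. citric acid
Reagents that add atoms: dimethyldioxirane CC1(C)OO1
Why: Soft enolisation can only remove H-3 and gives the linear silyl trienol ether 17 (the 7-OH is silylated as well), and in a vinylogous Rubottom oxidation DMDO epoxidises its terminal, least hindered C-2=C-3 bond from the β face, anti to both α methyl groups, the silyloxy epoxide collapsing to the 3β-hydroxy dienone (3S, trans to the C-4 methyl) before mild acid removes the TMS groups.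

**Step 10**
Reactants: 19 (R)-2-methylbutan-1-ol
Product: 21 (2E,4R)-2,4-dimethylhex-2-enal, via (R)-2-methylbutanal 20 (not isolated)
Conditions: TEMPO (10 mol %), PhI(OAc)2, CH2Cl2, rt; then Ph3P=C(Me)CHO, 40 °C
Reagents that add atoms: 2-(triphenylphosphoranylidene)propanal CC(C=O)=P(c1ccccc1)(c1ccccc1)c1ccccc1
Why: Oxoammonium oxidation gives the α-chiral aldehyde without epimerisation and the in situ Wittig reaction with the stabilised ylide gives the (E)-enal, the stereocentre coming unchanged from 19.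

**Step 11**
Reactants: 21 (2E,4R)-2,4-dimethylhex-2-enal
Product: 22 ethyl (2E,4E,6R)-4,6-dimethylocta-2,4-dienoate
Conditions: (EtO)2P(O)CH2CO2Et, NaH, THF, 0 °C → rt
Reagents that add atoms: triethyl phosphonoacetate CCOC(=O)CP(=O)(OCC)OCC
Why: Horner–Wadsworth–Emmons olefination gives the new (E)-alkene and leaves the existing alkene and stereocentre untouched.

**Step 12**
Reactants: 22 ethyl (2E,4E,6R)-4,6-dimethylocta-2,4-dienoate
Product: 23 (2E,4E,6R)-4,6-dimethylocta-2,4-dienoic acid
Conditions: LiOH, THF–MeOH–H2O, rt; then 1 M HCl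
Reagents that add atoms: lithium hydroxide [Li+].[OH-]
Why: Ester saponification, under which the remote C-6 stereocentre is not acidic enough to epimerise.

**Step 13**
Reactants: 18 (3S,4S,5S,7S)-12-acetoxy-3,7-dihydroxyeremophila-1,9,11(13)-trien-8-one; 23 (2E,4E,6R)-4,6-dimethylocta-2,4-dienoic acid
Product: 24 (3S,4S,5S,7S)-12-acetoxy-7-hydroxy-8-oxoeremophila-1,9,11(13)-trien-3-yl (2E,4E,6R)-4,6-dimethylocta-2,4-dienoate (target, CNP0160850.1)
Conditions: DCC, DMAP (cat.), CH2Cl2, 0 °C → rt
Reagents that add atoms: none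
Why: Steglich esterification acylates the secondary allylic 3-OH with retention at C-3, while the tertiary 7-OH is too hindered to react.

**Compound list**
1 | germacrone, (3E,7E)-3,7-dimethyl-10-(propan-2-ylidene)cyclodeca-3,7-dien-1-one | CC(C)=C1C/C=C(\C)CC/C=C(\C)CC1=O | starting material
2 | 8-oxoeudesm-7(11)-en-4-yl cation (trans-fused; C-10 methyl α, H-5 β) | CC(C)=C1C[C@@H]2[C+](C)CCC[C@@]2(C)CC1=O | intermediate
3 | 8-oxoeudesm-7(11)-en-5-yl cation (C-4 and C-10 methyls α, H-4 β) | CC(C)=C1C[C+]2[C@H](C)CCC[C@@]2(C)CC1=O | intermediate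
4 | 8-oxoeremophil-7(11)-en-10-yl cation (C-4 and C-5 methyls α, cis) | CC(C)=C1C[C@]2(C)[C+](CC1=O)CCC[C@H]2C | intermediate
5 | (4R,5S)-eremophila-7(11),9-dien-8-one (dehydrofukinone) | CC(C)=C1C[C@]2(C)C(=CC1=O)CCC[C@H]2C | intermediate
6 | (4R,5S)-11,12,13-trinoreremophil-9-ene-7,8-dione | O=C1C[C@]2(C)C(=CC1=O)CCC[C@H]2C | intermediate
7 | (4R,5R)-7-hydroxy-11,12,13-trinoreremophila-6,9-dien-8-one | OC1=C[C@]2(C)C(=CC1=O)CCC[C@H]2C | intermediate
8 | (4R,5R)-7-(tert-butyldimethylsilyloxy)-11,12,13-trinoreremophila-6,9-dien-8-one | CC(C)(C)[Si](C)(C)OC1=C[C@]2(C)C(=CC1=O)CCC[C@H]2C | intermediate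
9 | 2-bromoprop-2-en-1-ol | OCC(Br)=C | starting material
10 | [(2-bromoprop-2-en-1-yl)oxy](tert-butyl)dimethylsilane | CC(C)(C)[Si](C)(C)OCC(Br)=C | intermediate
11 | [3-(tert-butyldimethylsilyloxy)prop-1-en-2-yl]lithium | [Li]C(=C)CO[Si](C)(C)C(C)(C)C | intermediate
12 | (4R,5R,8R)-7-(tert-butyldimethylsilyloxy)-8-[3-(tert-butyldimethylsilyloxy)prop-1-en-2-yl]-11,12,13-trinoreremophila-6,9-dien-8-ol (8-OH α, alkenyl β) | C=C(CO[Si](C)(C)C(C)(C)C)[C@]1(O)C=C2CCC[C@@H](C)[C@]2(C)C=C1O[Si](C)(C)C(C)(C)C | intermediate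
13 | (4R,5S,8R)-8-hydroxy-8-(3-hydroxyprop-1-en-2-yl)-11,12,13-trinoreremophil-9-en-7-one | C=C(CO)[C@]1(O)C=C2CCC[C@@H](C)[C@]2(C)CC1=O | intermediate
14 | (4R,5S,7S)-7,12-dihydroxyeremophila-9,11(13)-dien-8-one | C=C(CO)[C@@]1(O)C[C@]2(C)C(=CC1=O)CCC[C@H]2C | intermediate
15 | (4R,5S,7S)-12-acetoxy-7-hydroxyeremophila-9,11(13)-dien-8-one | C=C(COC(C)=O)[C@@]1(O)C[C@]2(C)C(=CC1=O)CCC[C@H]2C | intermediate
16 | (4R,5S,7S)-12-acetoxy-7-hydroxyeremophila-1,9,11(13)-trien-8-one | C=C(COC(C)=O)[C@@]1(O)C[C@]2(C)C(=CC1=O)C=CC[C@H]2C | intermediate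
17 | (4R,5S,7S)-12-acetoxy-7,8-bis(trimethylsilyloxy)eremophila-1(10),2,8,11(13)-tetraene | C=C(COC(C)=O)[C@@]1(O[Si](C)(C)C)C[C@]2(C)C(C=C1O[Si](C)(C)C)=CC=C[C@H]2C | intermediate
18 | (3S,4S,5S,7S)-12-acetoxy-3,7-dihydroxyeremophila-1,9,11(13)-trien-8-one | C=C(COC(C)=O)[C@@]1(O)C[C@]2(C)C(=CC1=O)C=C[C@H](O)[C@H]2C | intermediate
19 | (R)-2-methylbutan-1-ol | CC[C@@H](C)CO | starting material
20 | (R)-2-methylbutanal | CC[C@@H](C)C=O | intermediate
21 | (2E,4R)-2,4-dimethylhex-2-enal | CC[C@@H](C)/C=C(\C)C=O | intermediate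
22 | ethyl (2E,4E,6R)-4,6-dimethylocta-2,4-dienoate | CCOC(=O)/C=C/C(C)=C/[C@H](C)CC | intermediate
23 | (2E,4E,6R)-4,6-dimethylocta-2,4-dienoic acid | OC(=O)/C=C/C(C)=C/[C@H](C)CC | intermediate
24 | (3S,4S,5S,7S)-12-acetoxy-7-hydroxy-8-oxoeremophila-1,9,11(13)-trien-3-yl (2E,4E,6R)-4,6-dimethylocta-2,4-dienoate | C=C(COC(C)=O)[C@@]1(O)C[C@]2(C)C(=CC1=O)C=C[C@H](OC(=O)/C=C/C(C)=C/[C@H](C)CC)[C@H]2C | target

**Totals**
Total step count: 13.
Longest linear sequence: 9 steps (1, 2, 3, 5, 6, 7, 8, 9, 13).

**Steps most likely to fail**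

Step 1 (the cascade may stop at eudesmadienones, give the trans-dimethyl isomer by deprotonation–reprotonation, or give low ee). The fallback abandons the germacrane cyclisation and builds the bicycle by annulation. It does not set out from a numbered compound: 1 is replaced by purchased 2-methylcyclohex-2-en-1-one F1, and it comes back to the route at 7. Copper/chiral phosphoramidite-catalysed asymmetric conjugate addition of AlMe3 to F1 gives (3R)-2,3-dimethylcyclohexan-1-one F2. Acid-catalysed Robinson annulation of F2 with but-3-en-2-one, the Michael step anti to the C-3 methyl, gives the cis-dimethyl octalone (4R,5S)-11,12,13-trinoreremophil-9-en-8-one F3. Its kinetic α′-enolate (LDA) is hydroxylated with MoOPH to (4R,5S)-7-hydroxy-11,12,13-trinoreremophil-9-en-8-one F4. Dess–Martin oxidation gives diketone 6, which enolises to 7.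

Step 6 (the fluoride-triggered α-ketol shift may stall, ring-contract by migration of C-9, or the addition in step 5 may show poor facial selectivity). The fallback sets out from 8 and comes back at 15; it adds the side chain directly to a C-7 ketone while C-8 is held at the alcohol level. Luche reduction of 8, with hydride anti to the C-5 methyl, gives (4R,5R,8S)-7-(tert-butyldimethylsilyloxy)-11,12,13-trinoreremophila-6,9-dien-8-ol F5. Catalytic KHMDS at −78 °C moves the silyl group from the enol oxygen to the alkoxide (1,4-O→O silyl migration) and protonation gives (4R,5S,8S)-8-(tert-butyldimethylsilyloxy)-11,12,13-trinoreremophil-9-en-7-one F6. Vinyllithium 11 adds to the C-7 ketone anti to both the C-5 methyl and the 8α-silyloxy group and gives (4R,5S,7S,8S)-8,12-bis(tert-butyldimethylsilyloxy)eremophila-9,11(13)-dien-7-ol F7. TBAF gives (4R,5S,7S,8S)-eremophila-9,11(13)-diene-7,8,12-triol F8, and selective acetylation of the primary alcohol gives (4R,5S,7S,8S)-12-acetoxyeremophila-9,11(13)-diene-7,8-diol F9. MnO2 oxidises the allylic C-8 alcohol of F9 to 15.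

Step 9 (DMDO may attack the enol-ether bond C-8=C-9 or C-10=C-1 instead of the terminal alkene).

**Further compounds**
F1 | step 1 | 2-methylcyclohex-2-en-1-one | CC1=CCCCC1=O
F2 | step 1 | (3R)-2,3-dimethylcyclohexan-1-one (C-2 epimers) | C[C@@H]1CCCC(=O)C1C
F3 | step 1 | (4R,5S)-11,12,13-trinoreremophil-9-en-8-one | O=C1CC[C@]2(C)C(=C1)CCC[C@H]2C
F4 | step 1 | (4R,5S)-7-hydroxy-11,12,13-trinoreremophil-9-en-8-one (C-7 epimers) | O=C1C(O)C[C@]2(C)C(=C1)CCC[C@H]2C
F5 | step 6 | (4R,5R,8S)-7-(tert-butyldimethylsilyloxy)-11,12,13-trinoreremophila-6,9-dien-8-ol | O[C@H]1C=C2CCC[C@@H](C)[C@]2(C)C=C1O[Si](C)(C)C(C)(C)C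
F6 | step 6 | (4R,5S,8S)-8-(tert-butyldimethylsilyloxy)-11,12,13-trinoreremophil-9-en-7-one | CC(C)(C)[Si](C)(C)O[C@H]1C=C2CCC[C@@H](C)[C@]2(C)CC1=O
F7 | step 6 | (4R,5S,7S,8S)-8,12-bis(tert-butyldimethylsilyloxy)eremophila-9,11(13)-dien-7-ol | C=C(CO[Si](C)(C)C(C)(C)C)[C@@]1(O)C[C@]2(C)C(=C[C@@H]1O[Si](C)(C)C(C)(C)C)CCC[C@H]2C
F8 | step 6 | (4R,5S,7S,8S)-eremophila-9,11(13)-diene-7,8,12-triol | C=C(CO)[C@@]1(O)C[C@]2(C)C(=C[C@@H]1O)CCC[C@H]2C
F9 | step 6 | (4R,5S,7S,8S)-12-acetoxyeremophila-9,11(13)-diene-7,8-diol | C=C(COC(C)=O)[C@@]1(O)C[C@]2(C)C(=C[C@@H]1O)CCC[C@H]2C
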